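**Plan** (numbering = azulene skeleton of the target: C1, C2 = CH2; C3 = C(OH)(iPr); C3a = CH; C4 = CH–O-acyl; C5 = CH=; C6 = C–CH3; C7 = C=O; C8 = CH2; C8a = C–CH3)
1. Retrosynthetic cuts, in order: the C4–O ester bond; the C6–CH3 bond and the C3–isopropyl bond; then, in one stroke, C4–C5 and C3a–C8a, back to an acyclic ynone tethered to a 1-silyloxy-vinylcyclopropane.
2. Enabling feature: the seven-membered ring holds a five-carbon unit C5–C6–C7(=O)–C8–C8a with the carbonyl on its middle carbon, which is a ring-opened 1-silyloxy-vinylcyclopropane (C8a=C8 vinyl, C7–OSi, C5/C6 cyclopropane CH2). It is flanked by the two-carbon unit C3a–C4 (an alkyne), and the chain C1–C2–C3 ties C8a to C3a.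
3. Forward: cyclopropanol/alkenyl iodide fragment, Negishi chain extension, ynone; rhodium-catalysed [5+2] cycloaddition closes the five- and seven-membered rings together; then isopropyl addition, C6 methylation, enol silane, hydroboration, acylation, Saegusa–Ito oxidation, desilylation.
4. Helpers: the C3 carbonyl activates the alkyne and keeps the precursor achiral, then accepts the isopropyl group. The silyloxy group activates the cyclopropane and leaves C7 masked as an enol silane.
5. Stereochemistry: C8a from the chiral rhodium catalyst; C3 by addition anti to the angular methyl; C3a and C4 together by syn hydroboration on the face anti to the C8a methyl and the C3 silyloxy group; alkene geometry from hydrozirconation.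

Key step: step 7

Assumption: the sense of induction of the chiral rhodium catalyst in step 7 cannot be predicted with confidence; the route is written for the ligand antipode that gives (8aR)-11, to be identified in the first experiment.

**Step 1**
Reactants: 1 (1-ethoxycyclopropoxy)trimethylsilane
Product: 3 1-(prop-1-yn-1-yl)cyclopropan-1-ol, via 1-ethoxycyclopropan-1-ol 2 (not isolated)
Conditions: MeOH, rt, evaporate; then CH3C≡CMgBr (2.5 equiv), THF, 0 °C → reflux; aq. NH4Cl
Reagents that add atoms: 1-propynylmagnesium bromide, CC#C[Mg]Br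
Why: Methanolysis gives the cyclopropanone hemiketal, whose magnesium salt releases cyclopropanone in situ for 1,2-addition of the alkynyl Grignard reagent (cyclopropanone-hemiketal route to 1-substituted cyclopropanols).

**Step 2**
Reactants: 3 1-(prop-1-yn-1-yl)cyclopropan-1-ol
Product: 4 tert-butyldimethyl{[1-(prop-1-yn-1-yl)cyclopropyl]oxy}silane
Conditions: TBSOTf, 2,6-lutidine, CH2Cl2, −78 → 0 °C
Reagents that add atoms: tert-butyldimethylsilyl trifluoromethanesulfonate, CC(C)(C)[Si](C)(C)OS(=O)(=O)C(F)(F)F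
Why: O-Silylation of the tertiary cyclopropanol under buffered conditions should proceed without ring opening and installs the donor group needed later on the cyclopropane.

**Step 3**
Reactants: 4 tert-butyldimethyl{[1-(prop-1-yn-1-yl)cyclopropyl]oxy}silane
Product: 6 (E)-tert-butyl{[1-(2-iodoprop-1-en-1-yl)cyclopropyl]oxy}dimethylsilane, via alkenylzirconocene chloride 5 (not isolated)
Conditions: Cp2Zr(H)Cl (1.5 equiv), THF, 40 °C; then I2, THF, 0 °C
Reagents that add atoms: Cp2Zr(H)Cl (zirconium of 5 only), [H][Zr](Cl)(C1C=CC=C1)C1C=CC=C1; iodine, II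
Why: syn-Hydrozirconation should place zirconium on the methyl-bearing alkyne carbon, remote from the quaternary cyclopropyl carbon, and iodinolysis with retention gives the iodide with methyl cis to the cyclopropyl group (hydrozirconation–iodination).

**Step 4**
Reactants: 6 (E)-tert-butyl{[1-(2-iodoprop-1-en-1-yl)cyclopropyl]oxy}dimethylsilane; 7 (3-ethoxy-3-oxopropyl)zinc bromide
Product: 8 ethyl (E)-5-{1-[(tert-butyldimethylsilyl)oxy]cyclopropyl}-4-methylpent-4-enoate
Conditions: Pd(OAc)2 (3 mol %), SPhos (6 mol %), THF, rt → 40 °C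
Reagents that add atoms: none
Why: Negishi coupling of the zinc homoenolate with the alkenyl iodide should proceed with retention of alkene geometry and brings in C1, C2 and C3.

**Step 5**
Reactants: 8 ethyl (E)-5-{1-[(tert-butyldimethylsilyl)oxy]cyclopropyl}-4-methylpent-4-enoate
Product: 9 (E)-5-{1-[(tert-butyldimethylsilyl)oxy]cyclopropyl}-N-methoxy-N,4-dimethylpent-4-enamide
Conditions: MeNH(OMe)·HCl, iPrMgCl, THF, −20 → 0 °C
Reagents that add atoms: N,O-dimethylhydroxylamine hydrochloride, CNOC.Cl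
Why: The magnesium amide formed in the flask converts the ester directly into the Weinreb amide.

**Step 6**
Reactants: 9 (E)-5-{1-[(tert-butyldimethylsilyl)oxy]cyclopropyl}-N-methoxy-N,4-dimethylpent-4-enamide
Product: 10 (E)-7-{1-[(tert-butyldimethylsilyl)oxy]cyclopropyl}-6-methylhept-6-en-1-yn-3-one
Conditions: HC≡CMgBr, THF, −20 → 0 °C; cold aq. NaHSO4 quench
Reagents that add atoms: ethynylmagnesium bromide, C#C[Mg]Br
Why: Weinreb ketone synthesis: the chelated adduct prevents over-addition, and the acidic quench keeps the liberated amine from adding to the terminal ynone.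

**Step 7**
Reactants: 10 (E)-7-{1-[(tert-butyldimethylsilyl)oxy]cyclopropyl}-6-methylhept-6-en-1-yn-3-one
Product: 11 (8aR)-7-[(tert-butyldimethylsilyl)oxy]-8a-methyl-2,5,6,8a-tetrahydroazulen-3(1H)-one (C3 ketone, C3a=C4 and C7=C8 double bonds)
Conditions: [RhCl(C2H4)2]2 (5 mol %), chiral BINOL-derived phosphoramidite (12 mol %), NaB[3,5-(CF3)2C6H3]4 (12 mol %), CH2Cl2 (0.02 M), 30 °C
Reagents that add atoms: none
Why: Cationic monovalent rhodium binds the vinylcyclopropane and opens one of its two equivalent strained C7–CH2 bonds to an allyl/alkyl rhodacycle (trivalent rhodium); the tethered ynone inserts into the Rh–C8a allyl terminus (C8a–C3a bond) and C(sp3)–C(sp2) reductive elimination joins C5 to C4, so both rings arise in one catalytic cycle. The closest known reaction is the rhodium-catalysed intramolecular [5+2] cycloaddition of alkyne-tethered vinylcyclopropanes, including 1-silyloxy donors and enantioselective variants with chiral phosphorus ligands. The cyclopentenone closes in a 5-exo sense through the migratory insertion (the chain C1–C2–C3 spans C8a and C3a), and the cycloheptadiene closes by the reductive elimination that completes the formal [5+2]. The only new stereocentre, quaternary C8a, is set by the chiral ligand, which selects the enantiotopic face of the (E)-trisubstituted alkene to which rhodium and then the alkyne are attached. The step needs enantiofacial selectivity and cycloaddition in preference to alkyne oligomerisation: the electron-poor tethered ynone, the unsubstituted cyclopropane (no regiochemical issue in ring opening) and the silyloxy group, which speeds ring opening and leaves C7 as an enol silane, secure reactivity and regiochemistry, while the sense of induction rests on the choice of ligand antipode.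

**Step 8**
Reactants: 11 (8aR)-7-[(tert-butyldimethylsilyl)oxy]-8a-methyl-2,5,6,8a-tetrahydroazulen-3(1H)-one
Product: 13 (3R,8aR)-3-hydroxy-8a-methyl-3-(propan-2-yl)-2,3,5,6,8,8a-hexahydroazulen-7(1H)-one, via tertiary alcohol silyl enol ether 12 (not isolated)
Conditions: iPrMgCl (1.5 equiv), LaCl3·2LiCl (30 mol %), THF, −40 → 0 °C; then AcOH, Bu4NF, 0 °C
Reagents that add atoms: isopropylmagnesium chloride, CC(C)[Mg]Cl
Why: Lanthanide-promoted 1,2-addition to the enone carbonyl should occur on the face anti to the pseudo-axial C8a methyl (as with five-ring ketones 1,3 to an angular methyl), placing OH cis to that methyl, while the enol silane masks C7 until fluoride unmasks the ketone.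

**Step 9**
Reactants: 13 (3R,8aR)-3-hydroxy-8a-methyl-3-(propan-2-yl)-2,3,5,6,8,8a-hexahydroazulen-7(1H)-one
Product: 15 (3R,8aR)-3-hydroxy-6,8a-dimethyl-3-(propan-2-yl)-2,3,5,6,8,8a-hexahydroazulen-7(1H)-one (C6 epimers), via dilithium alkoxide enolate 14 (not isolated)
Conditions: LiN(iPr)2 (2.3 equiv), THF, −78 °C; then MeI, −78 → −40 °C
Reagents that add atoms: lithium diisopropylamide (lithium of 14 only), [Li]N(C(C)C)C(C)C; methyl iodide, CI
Why: Kinetic deprotonation should occur at C6 and not at the neopentylic C8 next to quaternary C8a, so enolate alkylation puts the methyl on C6; the C6 configuration is irrelevant because this carbon becomes sp2.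

**Step 10**
Reactants: 15 (3R,8aR)-3-hydroxy-6,8a-dimethyl-3-(propan-2-yl)-2,3,5,6,8,8a-hexahydroazulen-7(1H)-one
Product: 16 (3R,8aR)-6,8a-dimethyl-3-(propan-2-yl)-3,7-bis[(triethylsilyl)oxy]-1,2,3,5,8,8a-hexahydroazulene (C3a=C4 and C6=C7 double bonds)
Conditions: Et3SiOTf (3 equiv), Et3N, CH2Cl2, 0 °C → rt
Reagents that add atoms: triethylsilyl trifluoromethanesulfonate, CC[Si](CC)(CC)OS(=O)(=O)C(F)(F)F
Why: Soft enolisation under equilibrating conditions should give the more substituted C6=C7 enol silane and silylate the tertiary alcohol in the same operation, masking C7 and fixing the later site of dehydrogenation.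

**Step 11**
Reactants: 16 (3R,8aR)-6,8a-dimethyl-3-(propan-2-yl)-3,7-bis[(triethylsilyl)oxy]-1,2,3,5,8,8a-hexahydroazulene
Product: 18 (3R,3aS,4S,8aR)-6,8a-dimethyl-3-(propan-2-yl)-3,7-bis[(triethylsilyl)oxy]-1,2,3,3a,4,5,8,8a-octahydroazulen-4-ol, via C4 alkylborane 17 (not isolated)
Conditions: BH3·SMe2, THF, 0 °C → rt; then NaBO3·4H2O, THF/H2O, rt
Reagents that add atoms: borane–dimethyl sulfide (boron of 17 only), C[S+](C)[BH3-]; sodium perborate (oxygen of 18), [Na+].[Na+].O[B-]1(O)OO[B-](O)(O)OO1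
Why: Hydroboration–oxidation of the trisubstituted alkene (boron to C4, hydrogen to C3a, syn) on the face anti to the C8a methyl and the C3 silyloxy group should give C3a–H and C4–OH cis to each other and trans to the angular methyl, while the tetrasubstituted enol silane reacts far more slowly.

**Step 12**
Reactants: 19 (E)-4-hydroxycinnamic acid (p-coumaric acid)
Product: 21 (E)-3-{4-[(tert-butyldimethylsilyl)oxy]phenyl}prop-2-enoic acid, via bis-silylated silyl ester 20 (not isolated)
Conditions: TBSCl (2.3 equiv), imidazole, DMF, rt; then AcOH/THF/H2O, rt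
Reagents that add atoms: tert-butyldimethylsilyl chloride, CC(C)(C)[Si](C)(C)Cl
Why: Exhaustive silylation followed by selective hydrolysis of the labile silyl ester leaves the phenol protected for the acylation.

**Step 13**
Reactants: 18 (3R,3aS,4S,8aR)-6,8a-dimethyl-3-(propan-2-yl)-3,7-bis[(triethylsilyl)oxy]-1,2,3,3a,4,5,8,8a-octahydroazulen-4-ol; 21 (E)-3-{4-[(tert-butyldimethylsilyl)oxy]phenyl}prop-2-enoic acid
Product: 23 (3R,3aS,4S,8aR)-6,8a-dimethyl-3-(propan-2-yl)-3,7-bis[(triethylsilyl)oxy]-1,2,3,3a,4,5,8,8a-octahydroazulen-4-yl (E)-3-{4-[(tert-butyldimethylsilyl)oxy]phenyl}prop-2-enoate, via mixed trichlorobenzoic anhydride 22 (not isolated)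
Conditions: 2,4,6-Cl3C6H2COCl, Et3N, THF, rt; then 18, DMAP, toluene, rt → 50 °C
Reagents that add atoms: 2,4,6-trichlorobenzoyl chloride (acyl group of 22 only), O=C(Cl)c1c(Cl)cc(Cl)cc1Cl
Why: Yamaguchi esterification acylates the hindered secondary C4–OH, the only free hydroxyl, under basic conditions that the enol silane tolerates.

**Step 14**
Reactants: 23 (the ester of step 13)
Product: 24 (3R,3aS,4S,8aR)-6,8a-dimethyl-7-oxo-3-(propan-2-yl)-3-[(triethylsilyl)oxy]-1,2,3,3a,4,7,8,8a-octahydroazulen-4-yl (E)-3-{4-[(tert-butyldimethylsilyl)oxy]phenyl}prop-2-enoate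
Conditions: Pd(OAc)2 (1.2 equiv), MeCN, rt
Reagents that add atoms: none
Why: Saegusa–Ito oxidation of the C6=C7 enol silane gives the C5=C6 enone by β-hydride elimination toward C5; C8a is quaternary, so no other ring enone can form.

**Step 15**
Reactants: 24 (the enone of step 14)
Product: 25 (3R,3aS,4S,8aR)-3-hydroxy-6,8a-dimethyl-7-oxo-3-(propan-2-yl)-1,2,3,3a,4,7,8,8a-octahydroazulen-4-yl (E)-3-(4-hydroxyphenyl)prop-2-enoate (target)
Conditions: HF·pyridine, THF/pyridine, 0 °C → rt
Reagents that add atoms: none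
Why: Fluoride-mediated global desilylation under mildly acidic conditions frees the phenol and the tertiary alcohol without touching the ester or the γ-acyloxy enone.

**Compound list**
1 | (1-ethoxycyclopropoxy)trimethylsilane | CCOC1(O[Si](C)(C)C)CC1 | starting material
2 | 1-ethoxycyclopropan-1-ol | CCOC1(O)CC1 | intermediate (not isolated)
3 | 1-(prop-1-yn-1-yl)cyclopropan-1-ol | CC#CC1(O)CC1 | intermediate
4 | tert-butyldimethyl{[1-(prop-1-yn-1-yl)cyclopropyl]oxy}silane | CC#CC1(O[Si](C)(C)C(C)(C)C)CC1 | intermediate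
5 | chlorobis(cyclopentadienyl){(E)-1-[1-(tert-butyldimethylsilyloxy)cyclopropyl]prop-1-en-2-yl}zirconium (Zr trans to cyclopropyl) | C/C(=C\C1(O[Si](C)(C)C(C)(C)C)CC1)[Zr](Cl)(C1C=CC=C1)C1C=CC=C1 | intermediate (not isolated)
6 | (E)-tert-butyl{[1-(2-iodoprop-1-en-1-yl)cyclopropyl]oxy}dimethylsilane | C/C(I)=C\C1(O[Si](C)(C)C(C)(C)C)CC1 | intermediate
7 | (3-ethoxy-3-oxopropyl)zinc bromide | CCOC(=O)CC[Zn]Br | starting material
8 | ethyl (E)-5-{1-[(tert-butyldimethylsilyl)oxy]cyclopropyl}-4-methylpent-4-enoate | CCOC(=O)CC/C(C)=C/C1(O[Si](C)(C)C(C)(C)C)CC1 | intermediate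
9 | (E)-5-{1-[(tert-butyldimethylsilyl)oxy]cyclopropyl}-N-methoxy-N,4-dimethylpent-4-enamide | CON(C)C(=O)CC/C(C)=C/C1(O[Si](C)(C)C(C)(C)C)CC1 | intermediate
10 | (E)-7-{1-[(tert-butyldimethylsilyl)oxy]cyclopropyl}-6-methylhept-6-en-1-yn-3-one | C#CC(=O)CC/C(C)=C/C1(O[Si](C)(C)C(C)(C)C)CC1 | intermediate
11 | (8aR)-7-[(tert-butyldimethylsilyl)oxy]-8a-methyl-2,5,6,8a-tetrahydroazulen-3(1H)-one | O=C1CC[C@]2(C)C=C(O[Si](C)(C)C(C)(C)C)CCC=C12 | intermediate
12 | (3R,8aR)-7-[(tert-butyldimethylsilyl)oxy]-8a-methyl-3-(propan-2-yl)-1,2,3,5,6,8a-hexahydroazulen-3-ol (present as its magnesium alkoxide) | CC(C)[C@]1(O)CC[C@]2(C)C=C(O[Si](C)(C)C(C)(C)C)CCC=C12 | intermediate (not isolated)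
13 | (3R,8aR)-3-hydroxy-8a-methyl-3-(propan-2-yl)-2,3,5,6,8,8a-hexahydroazulen-7(1H)-one | CC(C)[C@]1(O)CC[C@]2(C)CC(=O)CCC=C12 | intermediate
14 | dilithium salt of 13 (C3 alkoxide, C6=C7 enolate) | CC(C)[C@]1(O[Li])CC[C@]2(C)CC(O[Li])=CCC=C12 | intermediate (not isolated)
15 | (3R,8aR)-3-hydroxy-6,8a-dimethyl-3-(propan-2-yl)-2,3,5,6,8,8a-hexahydroazulen-7(1H)-one (C6 epimers) | CC(C)[C@]1(O)CC[C@]2(C)CC(=O)C(C)CC=C12 | intermediate
16 | (3R,8aR)-6,8a-dimethyl-3-(propan-2-yl)-3,7-bis[(triethylsilyl)oxy]-1,2,3,5,8,8a-hexahydroazulene | CC(C)[C@]1(O[Si](CC)(CC)CC)CC[C@]2(C)CC(O[Si](CC)(CC)CC)=C(C)CC=C12 | intermediate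
17 | C4-boryl (BH2) adduct of 16, boron and C3a–H on the face anti to the C8a methyl | CC(C)[C@]1(O[Si](CC)(CC)CC)CC[C@]2(C)CC(O[Si](CC)(CC)CC)=C(C)C[C@H](B)[C@@H]12 | intermediate (not isolated)
18 | (3R,3aS,4S,8aR)-6,8a-dimethyl-3-(propan-2-yl)-3,7-bis[(triethylsilyl)oxy]-1,2,3,3a,4,5,8,8a-octahydroazulen-4-ol | CC(C)[C@]1(O[Si](CC)(CC)CC)CC[C@]2(C)CC(O[Si](CC)(CC)CC)=C(C)C[C@H](O)[C@@H]12 | intermediate
19 | (E)-4-hydroxycinnamic acid | OC(=O)/C=C/c1ccc(O)cc1 | starting material
20 | tert-butyldimethylsilyl (E)-3-{4-[(tert-butyldimethylsilyl)oxy]phenyl}prop-2-enoate | CC(C)(C)[Si](C)(C)OC(=O)/C=C/c1ccc(O[Si](C)(C)C(C)(C)C)cc1 | intermediate (not isolated)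
21 | (E)-3-{4-[(tert-butyldimethylsilyl)oxy]phenyl}prop-2-enoic acid | OC(=O)/C=C/c1ccc(O[Si](C)(C)C(C)(C)C)cc1 | intermediate
22 | (E)-3-{4-[(tert-butyldimethylsilyl)oxy]phenyl}prop-2-enoic 2,4,6-trichlorobenzoic anhydride | O=C(/C=C/c1ccc(O[Si](C)(C)C(C)(C)C)cc1)OC(=O)c1c(Cl)cc(Cl)cc1Cl | intermediate (not isolated)
23 | (3R,3aS,4S,8aR)-6,8a-dimethyl-3-(propan-2-yl)-3,7-bis[(triethylsilyl)oxy]-1,2,3,3a,4,5,8,8a-octahydroazulen-4-yl (E)-3-{4-[(tert-butyldimethylsilyl)oxy]phenyl}prop-2-enoate | CC(C)[C@]1(O[Si](CC)(CC)CC)CC[C@]2(C)CC(O[Si](CC)(CC)CC)=C(C)C[C@H](OC(=O)/C=C/c3ccc(O[Si](C)(C)C(C)(C)C)cc3)[C@@H]12 | intermediate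
24 | (3R,3aS,4S,8aR)-6,8a-dimethyl-7-oxo-3-(propan-2-yl)-3-[(triethylsilyl)oxy]-1,2,3,3a,4,7,8,8a-octahydroazulen-4-yl (E)-3-{4-[(tert-butyldimethylsilyl)oxy]phenyl}prop-2-enoate | CC(C)[C@]1(O[Si](CC)(CC)CC)CC[C@]2(C)CC(=O)C(C)=C[C@H](OC(=O)/C=C/c3ccc(O[Si](C)(C)C(C)(C)C)cc3)[C@@H]12 | intermediate
25 | (3R,3aS,4S,8aR)-3-hydroxy-6,8a-dimethyl-7-oxo-3-(propan-2-yl)-1,2,3,3a,4,7,8,8a-octahydroazulen-4-yl (E)-3-(4-hydroxyphenyl)prop-2-enoate | CC(C)[C@]1(O)CC[C@]2(C)CC(=O)C(C)=C[C@H](OC(=O)/C=C/c3ccc(O)cc3)[C@@H]12 | target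

**Totals**
Total step count: 15. Longest linear sequence: 14 (steps 1–11 and 13–15).

**Steps most likely to fail**

Step 7. The insertion that creates the quaternary centre may not discriminate the enantiotopic alkene faces well enough, or oligomerisation of the terminal ynone may outrun cyclopropane opening with the chiral cationic catalyst. The fallback sets out from 10. The cycloaddition is run with achiral [Rh(CO)2Cl]2 (toluene, 80 °C), which should give the racemic cycloadduct F1. Reagent-controlled reduction of the enone carbonyl with (S)-2-methyl-CBS-oxazaborolidine and catecholborane (toluene, −78 °C) should turn the two enantiomers into the diastereomeric allylic alcohols (3R,8aR)-alcohol F2 and (3R,8aS)-alcohol F3, which are separated by chromatography. Oxidation of F2 with MnO2 (CH2Cl2, rt) comes back to the route at 11.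

Step 11. Borane may not discriminate the alkene faces, because the isopropyl group on the upper face competes with the C8a methyl and the C3 silyloxy group on the lower face; the enol silane may also be hydroborated. The fallback sets out from 16. Hydroboration–oxidation is run as in step 11 without regard to face, giving 18 together with its C3a,C4-bis-epimer F4. The mixture is oxidised with Dess–Martin periodinane (NaHCO3, CH2Cl2) to the cis-fused C4 ketone F5 and the trans-fused C4 ketone F6. Base equilibration at C3a (DBU, CH2Cl2) should funnel the material to trans-fused F6, in which the C4 carbonyl lies anti to the isopropyl group. Reagent-controlled reduction with (R)-2-methyl-CBS-oxazaborolidine and BH3·SMe2 (hydride to the lower face) comes back to the route at 18.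

Step 8. The branched Grignard reagent may reduce the hindered enone by β-hydride transfer or enolise it, and facial discrimination by the angular methyl may be eroded. The fallback sets out from 11. Addition of 2-propenylmagnesium bromide with LaCl3·2LiCl (a smaller sp2 nucleophile without β-hydrogen on an sp3 carbon) gives the isopropenyl carbinol enol silane F7, which is treated in the same flask with AcOH and Bu4NF to give the isopropenyl hydroxy ketone F8. Chemoselective hydrogenation of the 1,1-disubstituted alkene over the trisubstituted ring alkene with RhCl(PPh3)3 and H2 (benzene, rt) comes back to the route at 13.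

**Further compounds**
F1 | step 7 | racemic 7-[(tert-butyldimethylsilyl)oxy]-8a-methyl-2,5,6,8a-tetrahydroazulen-3(1H)-one | O=C1CCC2(C)C=C(O[Si](C)(C)C(C)(C)C)CCC=C12
F2 | step 7 | (3R,8aR)-7-[(tert-butyldimethylsilyl)oxy]-8a-methyl-1,2,3,5,6,8a-hexahydroazulen-3-ol | O[C@@H]1CC[C@]2(C)C=C(O[Si](C)(C)C(C)(C)C)CCC=C12
F3 | step 7 | (3R,8aS)-7-[(tert-butyldimethylsilyl)oxy]-8a-methyl-1,2,3,5,6,8a-hexahydroazulen-3-ol | O[C@@H]1CC[C@@]2(C)C=C(O[Si](C)(C)C(C)(C)C)CCC=C12
F4 | step 11 | (3R,3aR,4R,8aR)-6,8a-dimethyl-3-(propan-2-yl)-3,7-bis[(triethylsilyl)oxy]-1,2,3,3a,4,5,8,8a-octahydroazulen-4-ol (C3a,C4-bis-epimer of 18) | CC(C)[C@]1(O[Si](CC)(CC)CC)CC[C@]2(C)CC(O[Si](CC)(CC)CC)=C(C)C[C@@H](O)[C@H]12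
F5 | step 11 | (3R,3aS,8aR)-6,8a-dimethyl-3-(propan-2-yl)-3,7-bis[(triethylsilyl)oxy]-2,3,3a,5,8,8a-hexahydroazulen-4(1H)-one (cis-fused, C3a–H syn to the C8a methyl) | CC(C)[C@]1(O[Si](CC)(CC)CC)CC[C@]2(C)CC(O[Si](CC)(CC)CC)=C(C)CC(=O)[C@H]12
F6 | step 11 | (3R,3aR,8aR)-6,8a-dimethyl-3-(propan-2-yl)-3,7-bis[(triethylsilyl)oxy]-2,3,3a,5,8,8a-hexahydroazulen-4(1H)-one (trans-fused, C3a–H anti to the C8a methyl) | CC(C)[C@]1(O[Si](CC)(CC)CC)CC[C@]2(C)CC(O[Si](CC)(CC)CC)=C(C)CC(=O)[C@@H]12
F7 | step 8 | (3R,8aR)-7-[(tert-butyldimethylsilyl)oxy]-8a-methyl-3-(prop-1-en-2-yl)-1,2,3,5,6,8a-hexahydroazulen-3-ol | CC(=C)[C@]1(O)CC[C@]2(C)C=C(O[Si](C)(C)C(C)(C)C)CCC=C12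
F8 | step 8 | (3R,8aR)-3-hydroxy-8a-methyl-3-(prop-1-en-2-yl)-2,3,5,6,8,8a-hexahydroazulen-7(1H)-one | CC(=C)[C@]1(O)CC[C@]2(C)CC(=O)CCC=C12
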